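C2 is (R) in the target: priorities are O1 > C3 > C1' > H.

1. Retrosynthesis: first cut the two phenol protecting groups at O5 and O8. Then cut the C1'–C2 bond between the C17 side chain and the pyranone ring. Last, cut the C12'=C13' alkene of the chain and the C2 carbon of the pyranone ring (its bonds to O1 and C3).
2. Enabling feature: at the chromone oxidation level, O1–C2=C3–C4=O of the 4H-pyran-4-one ring is a flat vinylogous ester with C2 as its β-carbon. One alkyl transfer to C2 joins the halves, saturates C2–C3 to the chromanone and creates the only stereocentre.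
3. Ring part, forward: the benzene ring is bought as 2,5-dimethoxyphenol. An acetyl group is set between two oxygens by directed ortho-metalation, one carbon is added with DMF-DMA, and acid closes the pyranone ring. Me is then exchanged for MOM on the achiral chromone.
4. Chain part, forward: 12-bromododecanal and a pentylidene ylide give the Z-alkene by Wittig reaction, and the bromide becomes the Grignard reagent.
5. Stereochemistry: C2 (R) comes from a chiral ferrocenyl diphosphine on copper (Re-face attack at C2). The Z-alkene comes from a kinetic, lithium-free Wittig reaction. After step 8 only acid is used, because base opens the ring at O1–C2 (retro-oxa-Michael) and would scramble C2.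

Key step: step 8

Assumption: the sense of induction of the ferrocenyl diphosphine on this chromone is fixed by a pilot run with a simple n-alkyl Grignard reagent; both ligand antipodes are commercial, and the one that gives (R) at C2 is meant throughout.

Step 1
Reactants: 1 2,5-dimethoxyphenol
Product: 2 1,4-dimethoxy-2-(methoxymethoxy)benzene
Conditions: NaH, MOMCl, THF–DMF, 0 °C → rt
Reagents that add atoms: chloromethyl methyl ether (MOMCl), COCCl
Why: Williamson-type O-alkylation of the sodium phenoxide masks the future ring oxygen O1 as an acetal that also serves as a strong directing group for step 2.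

Step 2
Reactants: 2 1,4-dimethoxy-2-(methoxymethoxy)benzene
Product: 4 1-[3,6-dimethoxy-2-(methoxymethoxy)phenyl]ethan-1-one, via aryllithium 3 (not isolated)
Conditions: n-BuLi, THF, 0 °C; MeC(O)N(OMe)Me, −78 °C → rt; aq NH4Cl
Reagents that add atoms: N-methoxy-N-methylacetamide, CC(=O)N(C)OC
Why: Directed ortho-metalation should take the only ring C–H flanked by two oxygen substituents (OMOM and OMe, cooperative effect), and the Weinreb amide acylation stops at the methyl ketone.

Step 3
Reactants: 4 1-[3,6-dimethoxy-2-(methoxymethoxy)phenyl]ethan-1-one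
Product: 6 5,8-dimethoxy-4H-chromen-4-one, via enaminone 5 (not isolated)
Conditions: DMF-DMA (neat), 100 °C; evaporate; conc. HCl, MeOH, 50 °C
Reagents that add atoms: N,N-dimethylformamide dimethyl acetal (DMF-DMA), COC(OC)N(C)C
Why: In this enaminone chromone synthesis the methyl ketone condenses with DMF-DMA, acid removes the MOM group and the single freed phenol closes the pyranone ring by 6-endo addition–elimination of dimethylamine, so only the 5,8-pattern can arise.

Step 4
Reactants: 6 5,8-dimethoxy-4H-chromen-4-one
Product: 7 5,8-dihydroxy-4H-chromen-4-one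
Conditions: BBr3 (4 equiv), CH2Cl2, −78 °C → rt; H2O
Reagents that add atoms: none
Why: Lewis-acid cleavage of aryl methyl ethers is done on the robust, achiral chromone so that no strong Lewis acid ever meets the C2 stereocentre, the O1–C2 ether bond of the chromanone or the alkene.

Step 5
Reactants: 7 5,8-dihydroxy-4H-chromen-4-one
Product: 8 5,8-bis(methoxymethoxy)-4H-chromen-4-one
Conditions: NaH (2.5 equiv), MOMCl (3 equiv), DMF, 0 °C → rt, Ar
Reagents that add atoms: chloromethyl methyl ether (MOMCl), COCCl
Why: Double Williamson-type O-alkylation, with NaH needed because the 5-OH is hydrogen-bonded to C4=O, installs acetals that resist Grignard reagents and leave under mild acid.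

Step 6
Reactants: 9 12-bromododecan-1-ol
Product: 10 12-bromododecanal
Conditions: TEMPO (10 mol %), PhI(OAc)2, CH2Cl2, rt
Reagents that add atoms: none
Why: The oxoammonium (TEMPO/PhI(OAc)2) oxidation of a primary alcohol stops at the aldehyde and leaves the primary bromide untouched.

Step 7
Reactants: 10 12-bromododecanal; 11 pentyltriphenylphosphonium bromide
Product: 13 (5Z)-17-bromoheptadec-5-ene, via ylide 12 (not isolated)
Conditions: 11, NaHMDS, THF, 0 °C; 10, −78 °C → rt
Reagents that add atoms: none
Why: The lithium-free Wittig reaction of a non-stabilised ylide runs under kinetic control through the cis-oxaphosphetane and should give the Z-alkene, the aldehyde outcompeting the primary bromide for the ylide at −78 °C (traces of E-isomer are removable on AgNO3-silica).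

Step 8
Reactants: 13 (5Z)-17-bromoheptadec-5-ene; 8 5,8-bis(methoxymethoxy)-4H-chromen-4-one
Product: 16 (2R)-2-[(12Z)-heptadec-12-en-1-yl]-5,8-bis(methoxymethoxy)-2,3-dihydro-4H-chromen-4-one, via Grignard reagent 14 (not isolated), via magnesium enolate 15 (not isolated)
Conditions: 13, Mg, Et2O, reflux (→ 14, titrated); CuBr·SMe2 (5 mol %), reversed-Josiphos ligand (Cy2P on the ferrocene, Ph2P on the side chain, 6 mol %), 8, CH2Cl2, −78 °C, slow addition of 14 (1.5–2 equiv); sat. aq NH4Cl at −78 °C
Reagents that add atoms: none
Why: Transmetalation of 14 to the Cu(I)–diphosphine complex gives a chiral alkylcopper species that binds the C2=C3 π bond of 8 while MgBr+ activates C4=O (helped by the peri 5-OMOM oxygen), then oxidative addition at C2 to a Cu(III) σ-alkyl and reductive elimination form the C1'–C2 bond and leave magnesium enolate 15, which is protonated at C3 on the cold quench. The closest known reaction type is the copper/ferrocenyl-diphosphine-catalysed asymmetric conjugate addition of alkyl Grignard reagents to chromones, coumarins and cyclic enones. No ring is closed, since the pyranone ring is already present and is only saturated at C2–C3. The single new stereocentre C2 is controlled by the ligand alone because 8 is flat and achiral, and delivery of the alkyl group to the Re face of C2 (O1 → C3 → H clockwise) gives (R). The step needs 1,4- over 1,2-addition and the catalysed over the background pathway, which are secured by slow addition of 14 at −78 °C in a non-coordinating solvent and by the vinylogous-ester character of O1–C2=C3–C4=O that makes C2 the soft site. It also needs enolate 15 to keep its ring (no E1cB loss of the O1 phenoxide, which would racemise C2), secured by the cold quench, while the remote Z-alkene and the MOM acetals are inert to RMgBr/Cu(I).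

Step 9
Reactants: 16 (2R)-2-[(12Z)-heptadec-12-en-1-yl]-5,8-bis(methoxymethoxy)-2,3-dihydro-4H-chromen-4-one
Product: 17 (2R)-5,8-dihydroxy-2-[(12Z)-heptadec-12-en-1-yl]-2,3-dihydro-4H-chromen-4-one
Conditions: conc. HCl (0.5 equiv), degassed MeOH–THF, 40 °C, Ar
Reagents that add atoms: none
Why: Acid-catalysed transacetalisation of both aryl MOM ethers to methanol frees the hydroquinone without base, so retro-oxa-Michael opening at O1–C2 is avoided, C2 keeps its configuration and the isolated Z-alkene is untouched.

Compound list
1 | 2,5-dimethoxyphenol | COc1ccc(OC)c(O)c1 | starting material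
2 | 1,4-dimethoxy-2-(methoxymethoxy)benzene | COCOc1cc(OC)ccc1OC | intermediate
3 | [3,6-dimethoxy-2-(methoxymethoxy)phenyl]lithium | [Li]c1c(OCOC)c(OC)ccc1OC | intermediate
4 | 1-[3,6-dimethoxy-2-(methoxymethoxy)phenyl]ethan-1-one | CC(=O)c1c(OCOC)c(OC)ccc1OC | intermediate
5 | (E)-3-(dimethylamino)-1-[3,6-dimethoxy-2-(methoxymethoxy)phenyl]prop-2-en-1-one | CN(C)/C=C/C(=O)c1c(OCOC)c(OC)ccc1OC | intermediate
6 | 5,8-dimethoxy-4H-chromen-4-one | COc1ccc(OC)c2c1OC=CC2=O | intermediate
7 | 5,8-dihydroxy-4H-chromen-4-one | Oc1ccc(O)c2c1OC=CC2=O | intermediate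
8 | 5,8-bis(methoxymethoxy)-4H-chromen-4-one | COCOc1ccc(OCOC)c2c1OC=CC2=O | intermediate
9 | 12-bromododecan-1-ol | OCCCCCCCCCCCCBr | starting material
10 | 12-bromododecanal | O=CCCCCCCCCCCCBr | intermediate
11 | pentyltriphenylphosphonium bromide | CCCCC[P+](c1ccccc1)(c1ccccc1)c1ccccc1.[Br-] | starting material
12 | pentylidenetriphenylphosphorane | CCCCC=P(c1ccccc1)(c1ccccc1)c1ccccc1 | intermediate
13 | (5Z)-17-bromoheptadec-5-ene | CCCC/C=C\CCCCCCCCCCCBr | intermediate
14 | [(12Z)-heptadec-12-en-1-yl]magnesium bromide | CCCC/C=C\CCCCCCCCCCC[Mg]Br | intermediate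
15 | bromomagnesium (2R)-2-[(12Z)-heptadec-12-en-1-yl]-5,8-bis(methoxymethoxy)-2H-chromen-4-olate | CCCC/C=C\CCCCCCCCCCC[C@@H]1C=C(O[Mg]Br)c2c(OCOC)ccc(OCOC)c2O1 | intermediate
16 | (2R)-2-[(12Z)-heptadec-12-en-1-yl]-5,8-bis(methoxymethoxy)-2,3-dihydro-4H-chromen-4-one | CCCC/C=C\CCCCCCCCCCC[C@@H]1CC(=O)c2c(OCOC)ccc(OCOC)c2O1 | intermediate
17 | (2R)-5,8-dihydroxy-2-[(12Z)-heptadec-12-en-1-yl]-2,3-dihydro-4H-chromen-4-one | CCCC/C=C\CCCCCCCCCCC[C@@H]1CC(=O)c2c(O)ccc(O)c2O1 | target

Total step count: 9. Longest linear sequence: 7 (steps 1, 2, 3, 4, 5, 8, 9).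

Steps most likely to fail

Step 8. Three things may go wrong.
- The 5-alkoxy group donates into C4=O and may slow the catalysed addition, so the uncatalysed 1,2- and 1,4-pathways could erode facial selectivity.
- The C17 Grignard reagent may come out of solution at −78 °C.
- Warming before the quench may open the enolate ring.

The fallback gives up catalyst control and sets out from 8 and 14 (made from 13 as before). A CuI-catalysed, TMSCl-accelerated conjugate addition in THF at −40 °C should give the racemic 4-(trimethylsilyloxy)-2H-chromene F1. Dilute citric acid hydrolyses it to the racemic chromanone F2. Preparative chromatography on a chiral stationary phase separates 16 from its (S)-antipode F3. DBU in toluene returns F3 to F2 by reversible retro-oxa-Michael/oxa-Michael reaction. Only O1 can close the ring again because O5 is still protected, so the material is recycled. The fallback comes back to the route at 16.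

Step 9. Slow loss of the 8-O-MOM group may call for stronger acid. That would bring partial loss of configuration at C2 by ring opening, re-closure through the freed 5-OH to the 5,6-dioxygenated isomer, or air oxidation of the hydroquinone. The fallback replaces acetal by silyl protection and acid by buffered fluoride, and sets out from 7. TBSOTf and 2,6-lutidine in CH2Cl2 should give 5,8-bis(tert-butyldimethylsilyloxy)-4H-chromen-4-one F4. Conjugate addition of 14 under the conditions of step 8 should give the (R)-bis-silyl chromanone F5. Et3N·3HF in THF at 0 °C then frees both phenols. The fallback comes back to the route at 17.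

Step 2. The hindered aryllithium may act as a base toward the acetyl Weinreb amide (enolisation and return of 2), or the metalation may be incomplete. The fallback builds the pyranone ring from the oxygen side and sets out from 1. DABCO-catalysed oxa-Michael addition to ethyl propiolate should give ethyl (E)-3-(2,5-dimethoxyphenoxy)prop-2-enoate F6. LiOH in THF–H2O gives (E)-3-(2,5-dimethoxyphenoxy)prop-2-enoic acid F7. Eaton's reagent closes the ring by intramolecular Friedel–Crafts acylation at the only free position ortho to the aryloxy oxygen. The fallback comes back to the route at 6 and passes by 2–5.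

Further compounds
F1 | step 8 | rac-2-[(12Z)-heptadec-12-en-1-yl]-5,8-bis(methoxymethoxy)-4-(trimethylsilyloxy)-2H-chromene | CCCC/C=C\CCCCCCCCCCCC1C=C(O[Si](C)(C)C)c2c(OCOC)ccc(OCOC)c2O1
F2 | step 8 | rac-2-[(12Z)-heptadec-12-en-1-yl]-5,8-bis(methoxymethoxy)-2,3-dihydro-4H-chromen-4-one | CCCC/C=C\CCCCCCCCCCCC1CC(=O)c2c(OCOC)ccc(OCOC)c2O1
F3 | step 8 | (2S)-2-[(12Z)-heptadec-12-en-1-yl]-5,8-bis(methoxymethoxy)-2,3-dihydro-4H-chromen-4-one | CCCC/C=C\CCCCCCCCCCC[C@H]1CC(=O)c2c(OCOC)ccc(OCOC)c2O1
F4 | step 9 | 5,8-bis(tert-butyldimethylsilyloxy)-4H-chromen-4-one | CC(C)(C)[Si](C)(C)Oc1ccc(O[Si](C)(C)C(C)(C)C)c2c1OC=CC2=O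
F5 | step 9 | (2R)-5,8-bis(tert-butyldimethylsilyloxy)-2-[(12Z)-heptadec-12-en-1-yl]-2,3-dihydro-4H-chromen-4-one | CCCC/C=C\CCCCCCCCCCC[C@@H]1CC(=O)c2c(O[Si](C)(C)C(C)(C)C)ccc(O[Si](C)(C)C(C)(C)C)c2O1
F6 | step 2 | ethyl (E)-3-(2,5-dimethoxyphenoxy)prop-2-enoate | CCOC(=O)/C=C/Oc1cc(OC)ccc1OC
F7 | step 2 | (E)-3-(2,5-dimethoxyphenoxy)prop-2-enoic acid | OC(=O)/C=C/Oc1cc(OC)ccc1OC
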